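## Structural features

The target 21 is a monocyclic cyclohept-2-en-1-one: C1 is the ketone, C2 carries CH2OH, C5 is quaternary (methyl and 4-methylpent-3-enyl), C6 carries an (E)-2-acyloxyvinyl arm (an enol 3-methylbut-2-enoate) and C7 an acetonyl arm. C5, C6 and C7 are contiguous stereocentres (5S,6S,7R): the C6 and C7 arms are cis, and the homoprenyl chain on C5 is anti to the C6 arm. The enol ester is an acyl donor that does not survive nucleophiles, strong base or hydride, and the 2-(hydroxymethyl)enone is a Michael acceptor. C7–H is α to C1 and can epimerise; C1 and the acetonyl ketone form a 1,4-diketone, and the masked aldehyde carbon of the enol ester is 1,6 to the methyl ketone, so five-membered aldol closures threaten whenever these carbonyls are free together. The homoprenyl alkene tolerates neither ozone, peracids nor metal-hydride hydrogen-atom transfer. The real difficulty is a stereotriad with a quaternary centre on a flexible seven-membered ring, combined with four carbonyl-level functions that must be told apart. The key step uses the fact that each cis arm starts with a CH2 on C6 or C7 and ends in an oxidised carbon: these four carbons plus C6 and C7 form a six-membered ring whose C=C joins the future aldehyde carbon to the future methyl-ketone carbon. That ring is the Diels–Alder adduct of a 2-oxy-3-methylbutadiene on the C7=C6 alkene of a cycloheptadienone in which C5 is still sp2.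

## Logic of the disconnections

21 to 19: the O–Si bond (21 to 20) and then the O–acyl bond of the enol ester (20 to 19) are cut first, because the enol ester tolerates none of the basic, reductive or oxidative steps used elsewhere and a free primary alcohol would compete for the acylating agent. The gain is that every C–C bond and stereocentre is settled before the most fragile group appears. The forward demand is an E-selective O-acylation of an aldehyde enol beside two ketones, and a desilylation mild enough for the enol ester.

19 to 18: the aldehyde carbon of the C6 arm and the ketone carbon of the C7 arm are reconnected as the two carbinol carbons of a vicinal diol. This replaces the 1,4-diketone and the 1,6-keto aldehyde by one inert cis-fused six-membered ring that also locks C6 against C7. The forward glycol cleavage must leave enone, alkene and silyl ether alone; it delivers the C6 arm directly at the aldehyde level, so no acid has to be reduced beside ketones (the cost of opening the ring by ozonolysis).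

18 to 13: at C2 the O–Si bond (18 to 17), the C2–CH2OH bond (17 to 16) and the C2=C3 double bond (16 to 13) are removed in turn. With the methyl ketone still masked, C1 is the only ketone in 13 and C2 its only unhindered α-carbon, so desaturation has a single site. The demand is kinetic enolisation at C2 without touching C7–H, then α-hydroxymethylation of a seven-membered enone.

13 to 11: the homoprenyl chain is cut at its trisubstituted C=C (13 to 12, olefination of an aldehyde by a three-carbon ylide) and at C5–CH2 (12 to 11, Markovnikov hydroalkylation of the C4=C5 alkene by a three-carbon enal). This removes the quaternary centre. The forward radical at C5 must be trapped anti to the C6–CH2 bond, and the step must precede the introduction of any other alkene that a metal hydride could attack.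

11 to 8: the C–H bond of the secondary carbinol (11 to 10) and the C–O bond of the tertiary carbinol (10 to 8) are cut, leading back to the silyl enol ether of the cycloadduct. The enol ether is the most electron-rich alkene of 8 and the six-ring ketone of 10 is activated by its neighbouring hydroxyl, so both steps can be chemoselective. The configuration of the two carbinol carbons is immaterial because step 14 destroys both.

8 to 5 and 7: the C6–CH2 and C7–CH2 bonds are cut in a retro-(4+2) sense. One bicyclic compound with two stereocentres becomes two achiral partners. The forward step needs site selectivity for C7=C6 over C5=C4, regiochemistry from the silyloxy group, and enantioface selection by a chiral Lewis acid; the cis fusion is inherent. The skeletons of 5 and 7 are kept unchanged, with the bulky silyl group on 7 retained for acid stability, and 8 was checked against the target: it must be (6S,7R) in target numbering.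

5 to 1, and 7 to 6: 5 is traced through 4, 3 and 2 to 1 by removing the one carbon inserted between the carbonyl carbon and its α-carbon (cyclopropanation and oxidative ring opening of a linear dienol silyl ether). The demand is the linear, not the cross-conjugated, dienol ether. 7 is the O-silylated enol form of 6.

## Other disconnections considered

Alternative 1: the ring is cut at C1–C2 and C5–C6. Forward, a Fischer-type chromium alkenyl(alkoxy)carbene with a menthol-derived chiral alkoxy group, of the handedness that leads to the 5S,6S series, would cyclopropanate the terminal alkene of (Z)-4,8-dimethylnona-1,3,7-triene A2, and the cis-divinylcyclopropane would undergo Cope rearrangement in the same flask to the cycloheptadiene A1.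
- In favour: the seven-membered ring, the quaternary C5 with its homoprenyl chain and the adjacent C6 centre arise in one operation, with their relative configuration transcribed from two alkene geometries through a boat transition state. On the construction of C5 this is better than the chosen plan, which needs a separate radical step; on ring formation it is at least equal, since no ring expansion is needed.
- Against: absolute control rests on a stoichiometric auxiliary and stoichiometric chromium, and a simple terminal diene alkene is a reluctant partner for such carbenes. The C6 arm of A1 is one carbon short and the C7 arm is absent. C7 would have to be alkylated after enol ether hydrolysis, where the electrophile should enter trans to the C6 substituent, the opposite of what is needed. C3=C4 must then be saturated beside the homoprenyl alkene, and C2 still needs its substituent and unsaturation.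
- Comparison: both plans rely on pericyclic stereospecificity. The chosen plan obtains the cis C6/C7 pair from a concerted cycloaddition, not from an enolate alkylation. The step gain of alternative 1 at the key step would be paid back in the longer adjustment afterwards.

Alternative 2: the ring is cut at C4–C5 and C6–C7. Forward, an oxidopyrylium generated by base from an acetoxypyranone would add across a tethered E-trisubstituted alkene to give the bridged tetracycle A3.
- In favour: the reaction is intramolecular and concerted, so as a ring-forming event it is the equal of the chosen cycloaddition. It sets C5 and C6 together from the alkene geometry, which is better than a separate radical step. It delivers the C1 ketone, the C2=C3 alkene and the oxygenated C2 substituent ready-made, which is clearly better than desaturation plus hydroxymethylation. Its acetonide tether hides both arms as a glycol, the same device used in the chosen endgame.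
- Against: the oxygen bridge between C7 and C4 must be excised. That means reductive C7–O cleavage, with C7 set anew by protonation, followed by deoxygenation of a γ-hydroxy enone that is prone to elimination. Facial selectivity depends on the tether stereocentres, which have to be made enantioenriched beforehand, and the linear precursor is long.
- Comparison: alternative 2 is structurally more convergent at the key step. It is less economical in redox steps and in the length of the route to the precursor.

Alternative 3: the ring is cut at C1–C7. Forward, a chiral triazolium-derived carbene would convert a C1 aldehyde into an acyl anion equivalent that adds to C7 of a tethered enone (Stetter reaction) to give the cycloheptanone A4, with C6 taken from (R)-limonene A5.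
- In favour: the absolute configuration at C6 is bought from the chiral pool, which is equal to or better than catalytic induction. The exocyclic methylene of A4 is a better hydrogen-atom-transfer substrate than the trisubstituted alkene of the chosen plan. The C6 arm is already at the alcohol level.
- Against: seven-membered Stetter closure onto a β-alkyl enone has little precedent. C7 would be created α to a 1,4-diketone and is epimerisable, so the cis relationship would rest on catalyst–substrate matching. The methyl ketone would be present from the key step on, which complicates regioselective work at C2. Degrading A5 and extending its isopropenyl methyl by three carbons costs many steps.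
- Comparison: the chosen plan sets C6 and C7 together and stereospecifically, and keeps the methyl ketone masked to the end. Alternative 3 would be superior only in the source of absolute configuration and in the ease of the radical step.

Key step: step 6

Assumption 1: on the α-C–H···O binding model the oxazaborolidinium from (R)-α,α-diphenylprolinol leaves the C7-Re/C6-Si face of bound 5 open; both antipodes of the catalyst are available, so only its hand changes if the sense proves opposite.

Assumption 2: the carbinol configurations drawn for 9 to 18 are those expected from convex-face oxygen transfer and intramolecular hydride delivery; both centres are destroyed in step 14, so the route does not depend on them.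

Assumption 3: 3-methylbut-2-enoic anhydride is taken as a purchasable reagent (otherwise it is made from the acid and a carbodiimide).

## Steps

Step 1
Reactants: 1 3-methylcyclohex-2-en-1-one
Product: 2 3-methyl-1-(trimethylsilyloxy)cyclohexa-1,3-diene
Conditions: TMSCl, NaI, Et3N, MeCN, rt
Reagents that add atoms: chlorotrimethylsilane C[Si](C)(C)Cl
Why: Equilibrating silylation (iodosilane formed in the flask, amine base) gives the thermodynamic, linearly conjugated dienol ether with both alkenes endocyclic; the cross-conjugated kinetic isomer is avoided because it would ring-expand to the wrong dienone.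

Step 2
Reactants: 2 3-methyl-1-(trimethylsilyloxy)cyclohexa-1,3-diene
Product: 3 racemic 2-methyl-6-(trimethylsilyloxy)bicyclo[4.1.0]hept-2-ene
Conditions: Et2Zn, CH2I2, Et2O, 0 °C to rt
Reagents that add atoms: diiodomethane ICI
Why: Furukawa-modified Simmons–Smith cyclopropanation is fastest at the electron-rich silyl enol ether alkene, so about one equivalent of carbenoid leaves the methyl-substituted alkene alone; the ring fusion can only be cis and the racemate is irrelevant because both centres are lost in step 3.

Step 3
Reactants: 3 racemic 2-methyl-6-(trimethylsilyloxy)bicyclo[4.1.0]hept-2-ene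
Product: 4 racemic 3-chloro-4-methylcyclohept-4-en-1-one
Conditions: FeCl3, DMF, 0 °C to rt
Reagents that add atoms: iron trichloride Cl[Fe](Cl)Cl
Why: One-electron oxidation of the siloxycyclopropane by trivalent iron cleaves the internal cyclopropane bond to a ring-expanded allylic β-keto radical, which takes chlorine from a second FeCl3 (Saegusa ring expansion); an allylic isomer of the chloride converges in step 4.

Step 4
Reactants: 4 racemic 3-chloro-4-methylcyclohept-4-en-1-one
Product: 5 4-methylcyclohepta-2,4-dien-1-one
Conditions: NaOAc, MeOH, reflux
Reagents that add atoms: none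
Why: E1cB loss of HCl from the β-chloro ketone (vinylogous loss from the allylic isomer) gives the conjugated dienone under buffered conditions too mild to move the diene out of conjugation.

Step 5
Reactants: 6 3-methylbut-3-en-2-one
Product: 7 3-methyl-2-(triisopropylsilyloxy)buta-1,3-diene
Conditions: TIPSOTf, Et3N, CH2Cl2, 0 °C
Reagents that add atoms: triisopropylsilyl trifluoromethanesulfonate CC(C)[Si](OS(=O)(=O)C(F)(F)F)(C(C)C)C(C)C
Why: Soft enolisation and O-silylation; the acetyl methyl is the only enolisable position, so a single 2-silyloxydiene forms.

Step 6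
Reactants: 5 4-methylcyclohepta-2,4-dien-1-one; 7 3-methyl-2-(triisopropylsilyloxy)buta-1,3-diene
Product: 8 (4aR,9aS)-3,9-dimethyl-2-(triisopropylsilyloxy)-1,4,4a,6,7,9a-hexahydro-5H-benzo[7]annulen-5-one (cis-fused; 6S,7R in target numbering)
Conditions: (R)-3,3-diphenyl-1-(o-tolyl)tetrahydro-1H,3H-pyrrolo[1,2-c][1,3,2]oxazaborole (20 mol %), Tf2NH (18 mol %), 7 (2 equiv), CH2Cl2, −78 to −40 °C
Reagents that add atoms: none
Why: The triflimide-activated oxazaborolidinium binds the C1 carbonyl of 5 through the lone pair syn to C7 (α-C–H···O contact), lowering the LUMO of the conjugated C7=C6 alkene, and the electron-rich diene 7 adds in a normal-demand, concerted but asynchronous (4+2) cycloaddition in which the C6–CH2 bond is the more advanced. The closest known reaction type is the oxazaborolidinium-catalysed Diels–Alder reaction of cyclic enones with 2-silyloxy-1,3-dienes. The six-membered carbocycle closes by suprafacial addition of both diene termini to one face of the Z ring alkene, so C6–H and C7–H are cis whichever face is used. The absolute configuration of both new centres is set by the catalyst alone: its aryl group shields one face of the bound dienone and 7 approaches the C7-Re/C6-Si face, giving (6S,7R). Site selectivity for C7=C6 over C5=C4 follows from direct conjugation to the complexed carbonyl and from the methyl group on C5. Regiochemistry follows from the silyloxy group, which makes the adjacent terminal CH2 the most nucleophilic carbon and pairs it with the β-carbon C6, so the oxygenated carbon lies in the C6 arm and the methyl-bearing carbon in the C7 arm. Both diene termini are unsubstituted, so there is no endo/exo issue, and the bulky silyl group resists protodesilylation by the strong acid.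

Step 7
Reactants: 8 (4aR,9aS)-3,9-dimethyl-2-(triisopropylsilyloxy)-1,4,4a,6,7,9a-hexahydro-5H-benzo[7]annulen-5-one
Product: 10 (4aR,9aS)-3-hydroxy-3,9-dimethyl-3,4,4a,6,7,9a-hexahydro-1H-benzo[7]annulene-2,5-dione (3-OH cis to the ring-fusion hydrogens), via silyloxy epoxide 9 (not isolated)
Conditions: dimethyldioxirane, acetone/CH2Cl2, −78 to −20 °C; then HF·pyridine, THF, 0 °C
Reagents that add atoms: dimethyldioxirane CC1(C)OO1
Why: Rubottom oxidation: the electrophilic dioxirane epoxidises the tetrasubstituted silyl enol ether much faster than the trisubstituted ring alkene, from the face of the ring-fusion hydrogens (convex face of the cis-fused bicycle); fluoride then removes silicon and the alkoxy epoxide opens to the α-hydroxy ketone.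

Step 8
Reactants: 10 (4aR,9aS)-3-hydroxy-3,9-dimethyl-3,4,4a,6,7,9a-hexahydro-1H-benzo[7]annulene-2,5-dione
Product: 11 (4aR,9aS)-2,3-dihydroxy-3,9-dimethyl-1,2,3,4,4a,6,7,9a-octahydro-5H-benzo[7]annulen-5-one (trans-diol; 3-OH cis to the ring-fusion hydrogens)
Conditions: Me4NBH(OAc)3, MeCN/AcOH, −30 to 0 °C
Reagents that add atoms: none
Why: Hydroxyl-directed triacetoxyborohydride reduction: the tertiary alcohol exchanges onto boron and delivers hydride intramolecularly to the adjacent ketone, giving the trans-diol, while the unactivated C1 ketone is not reduced by this mild hydride.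

Step 9
Reactants: 11 (4aR,9aS)-2,3-dihydroxy-3,9-dimethyl-1,2,3,4,4a,6,7,9a-octahydro-5H-benzo[7]annulen-5-one
Product: 12 3-[(4aR,9aS)-2,3-dihydroxy-3,9-dimethyl-5-oxodecahydro-1H-benzo[7]annulen-9-yl]propanal (C9 quaternary; methyl cis and chain trans to the C9a–C1 bond)
Conditions: acrolein, Fe(acac)3, PhSiH3, EtOH/ethylene glycol, 40 °C
Reagents that add atoms: acrolein C=CC=O
Why: Metal-hydride hydrogen-atom transfer puts H on C4 (target numbering) and leaves the tertiary C5 radical, which adds to acrolein (Giese addition) on the face anti to the C6–CH2 bond, away from the cis-fused six-membered ring, and so sets C5; the adduct radical is reduced by divalent iron and protonated by ethanol.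

Step 10
Reactants: 12 3-[(4aR,9aS)-2,3-dihydroxy-3,9-dimethyl-5-oxodecahydro-1H-benzo[7]annulen-9-yl]propanal
Product: 13 (4aR,9aS)-2,3-dihydroxy-3,9-dimethyl-9-(4-methylpent-3-en-1-yl)decahydro-5H-benzo[7]annulen-5-one
Conditions: i-PrPPh3I, n-BuLi, THF, 0 °C; then 12, −78 to 0 °C (ylide 3.2 equiv)
Reagents that add atoms: isopropyltriphenylphosphonium iodide CC(C)[P+](c1ccccc1)(c1ccccc1)c1ccccc1.[I-]
Why: Wittig olefination with the non-stabilised isopropylidene ylide is far faster at the aldehyde than at the hindered C1 ketone at low temperature; two equivalents are consumed reversibly by the hydroxyl groups, which return on work-up.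

Step 11
Reactants: 13 (4aR,9aS)-2,3-dihydroxy-3,9-dimethyl-9-(4-methylpent-3-en-1-yl)decahydro-5H-benzo[7]annulen-5-one
Product: 16 (4aR,9aS)-2,3-dihydroxy-3,9-dimethyl-9-(4-methylpent-3-en-1-yl)-1,2,3,4,4a,8,9,9a-octahydro-5H-benzo[7]annulen-5-one (C6=C7 enone), via tris(trimethylsilyl) derivative 14 (not isolated), via bis(trimethylsilyl) ether 15 (not isolated)
Conditions: LiN(i-Pr)2 (3.5 equiv), TMSCl, THF, −78 °C; Pd(OAc)2, MeCN, rt; then 1 M HCl, THF, 0 °C
Reagents that add atoms: none
Why: Kinetic deprotonation of the only ketone at its unhindered α-CH2 with silylation in the flask (the two hydroxyls are silylated as well), then Saegusa–Ito oxidation by divalent palladium with β-hydride elimination towards the ring CH2; dilute acid removes the two silyl ethers, and the ring-fusion C–H α to the ketone is not touched.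

Step 12
Reactants: 16 (4aR,9aS)-2,3-dihydroxy-3,9-dimethyl-9-(4-methylpent-3-en-1-yl)-1,2,3,4,4a,8,9,9a-octahydro-5H-benzo[7]annulen-5-one
Product: 17 (4aR,9aS)-2,3-dihydroxy-6-(hydroxymethyl)-3,9-dimethyl-9-(4-methylpent-3-en-1-yl)-1,2,3,4,4a,8,9,9a-octahydro-5H-benzo[7]annulen-5-one
Conditions: aq. HCHO, DMAP, THF/H2O, rt
Reagents that add atoms: formaldehyde C=O
Why: Morita–Baylis–Hillman reaction: the amine adds reversibly to the β-carbon, the resulting enolate is hydroxymethylated at the α-carbon and the catalyst is expelled; no strong base is present and the diol and the homoprenyl alkene are spectators.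

Step 13
Reactants: 17 (4aR,9aS)-2,3-dihydroxy-6-(hydroxymethyl)-3,9-dimethyl-9-(4-methylpent-3-en-1-yl)-1,2,3,4,4a,8,9,9a-octahydro-5H-benzo[7]annulen-5-one
Product: 18 (4aR,9aS)-6-[(tert-butyldimethylsilyloxy)methyl]-2,3-dihydroxy-3,9-dimethyl-9-(4-methylpent-3-en-1-yl)-1,2,3,4,4a,8,9,9a-octahydro-5H-benzo[7]annulen-5-one
Conditions: TBSCl, imidazole, CH2Cl2, 0 °C
Reagents that add atoms: tert-butyldimethylsilyl chloride CC(C)(C)[Si](C)(C)Cl
Why: The bulky chlorosilane silylates the primary allylic hydroxyl selectively over the hindered secondary and tertiary ones, which must stay free for the glycol cleavage.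

Step 14
Reactants: 18 (4aR,9aS)-6-[(tert-butyldimethylsilyloxy)methyl]-2,3-dihydroxy-3,9-dimethyl-9-(4-methylpent-3-en-1-yl)-1,2,3,4,4a,8,9,9a-octahydro-5H-benzo[7]annulen-5-one
Product: 19 (5S,6S,7R)-2-[(tert-butyldimethylsilyloxy)methyl]-5-methyl-5-(4-methylpent-3-en-1-yl)-6-(2-oxoethyl)-7-(2-oxopropyl)cyclohept-2-en-1-one
Conditions: NaIO4, THF/pH 7 buffer, 0 °C
Reagents that add atoms: none
Why: Periodate glycol cleavage through the cyclic periodate ester (accessible from the diequatorial conformer of the trans-diol) opens the sacrificial ring and releases the C6 acetaldehyde arm and the C7 acetonyl arm at their final oxidation levels in one neutral step.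

Step 15
Reactants: 19 (5S,6S,7R)-2-[(tert-butyldimethylsilyloxy)methyl]-5-methyl-5-(4-methylpent-3-en-1-yl)-6-(2-oxoethyl)-7-(2-oxopropyl)cyclohept-2-en-1-one
Product: 20 (5S,6S,7R)-2-[(tert-butyldimethylsilyloxy)methyl]-5-methyl-5-(4-methylpent-3-en-1-yl)-6-[(E)-2-(3-methylbut-2-enoyloxy)ethenyl]-7-(2-oxopropyl)cyclohept-2-en-1-one
Conditions: (Me2C=CHCO)2O, Et3N, DMAP, CH2Cl2, 0 °C to rt
Reagents that add atoms: 3-methylbut-2-enoic anhydride CC(C)=CC(=O)OC(=O)C=C(C)C
Why: Amine-mediated enolisation of the aldehyde and O-acylation by the acylpyridinium (enol ester formation); the aldehyde enolises far more readily than the ketones, and the E isomer should be favoured because the Z isomer presses the acyloxy group against the bulky ring carbon C6.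

Step 16
Reactants: 20 (5S,6S,7R)-2-[(tert-butyldimethylsilyloxy)methyl]-5-methyl-5-(4-methylpent-3-en-1-yl)-6-[(E)-2-(3-methylbut-2-enoyloxy)ethenyl]-7-(2-oxopropyl)cyclohept-2-en-1-one
Product: 21 (5S,6S,7R)-2-(hydroxymethyl)-5-methyl-5-(4-methylpent-3-en-1-yl)-6-[(E)-2-(3-methylbut-2-enoyloxy)ethenyl]-7-(2-oxopropyl)cyclohept-2-en-1-one (target)
Conditions: HF·pyridine, pyridine, THF, 0 °C
Reagents that add atoms: none
Why: Fluoride-induced Si–O cleavage under buffered, non-basic conditions that leave the enol ester, the enone and the ketones untouched.

## Compound list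

1 | 3-methylcyclohex-2-en-1-one | CC1=CC(=O)CCC1 | starting material
2 | 3-methyl-1-(trimethylsilyloxy)cyclohexa-1,3-diene | C[Si](C)(C)OC1=CC(C)=CCC1 | intermediate
3 | racemic 2-methyl-6-(trimethylsilyloxy)bicyclo[4.1.0]hept-2-ene (ring fusion necessarily cis) | C[Si](C)(C)OC12CC1C(C)=CCC2 | intermediate
4 | racemic 3-chloro-4-methylcyclohept-4-en-1-one | O=C1CC(Cl)C(C)=CCC1 | intermediate
5 | 4-methylcyclohepta-2,4-dien-1-one | O=C1C=CC(C)=CCC1 | intermediate
6 | 3-methylbut-3-en-2-one | CC(=O)C(C)=C | starting material
7 | 3-methyl-2-(triisopropylsilyloxy)buta-1,3-diene | C=C(C)C(=C)O[Si](C(C)C)(C(C)C)C(C)C | intermediate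
8 | (4aR,9aS)-3,9-dimethyl-2-(triisopropylsilyloxy)-1,4,4a,6,7,9a-hexahydro-5H-benzo[7]annulen-5-one; cis-fused, 6S,7R in target numbering | O=C1CCC=C(C)[C@H]2CC(O[Si](C(C)C)(C(C)C)C(C)C)=C(C)C[C@@H]12 | intermediate
9 | 2,3-epoxide of 8 (2-silyloxy oxirane), epoxide oxygen on the face of the ring-fusion hydrogens | O=C1CCC=C(C)[C@H]2C[C@]3(O[Si](C(C)C)(C(C)C)C(C)C)O[C@]3(C)C[C@@H]12 | intermediate (not isolated)
10 | (4aR,9aS)-3-hydroxy-3,9-dimethyl-3,4,4a,6,7,9a-hexahydro-1H-benzo[7]annulene-2,5-dione; 3-OH cis to H-4a and H-9a | O=C1CCC=C(C)[C@H]2CC(=O)[C@@](O)(C)C[C@@H]12 | intermediate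
11 | (4aR,9aS)-2,3-dihydroxy-3,9-dimethyl-1,2,3,4,4a,6,7,9a-octahydro-5H-benzo[7]annulen-5-one; 3-OH cis to the ring-fusion hydrogens, 2-OH trans to 3-OH | O=C1CCC=C(C)[C@H]2C[C@@H](O)[C@@](O)(C)C[C@@H]12 | intermediate
12 | 3-[(4aR,9aS)-2,3-dihydroxy-3,9-dimethyl-5-oxodecahydro-1H-benzo[7]annulen-9-yl]propanal; chain on C9 trans to the C9a–C1 bond | O=C1CCC[C@](C)(CCC=O)[C@H]2C[C@@H](O)[C@@](O)(C)C[C@@H]12 | intermediate
13 | (4aR,9aS)-2,3-dihydroxy-3,9-dimethyl-9-(4-methylpent-3-en-1-yl)decahydro-5H-benzo[7]annulen-5-one | O=C1CCC[C@](C)(CCC=C(C)C)[C@H]2C[C@@H](O)[C@@](O)(C)C[C@@H]12 | intermediate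
14 | tris(trimethylsilyl) derivative of 13: C5=C6 silyl enol ether and both hydroxyls silylated | C[Si](C)(C)OC1=CCC[C@](C)(CCC=C(C)C)[C@H]2C[C@@H](O[Si](C)(C)C)[C@@](O[Si](C)(C)C)(C)C[C@@H]12 | intermediate (not isolated)
15 | bis(trimethylsilyl) ether of 16 | O=C1C=CC[C@](C)(CCC=C(C)C)[C@H]2C[C@@H](O[Si](C)(C)C)[C@@](O[Si](C)(C)C)(C)C[C@@H]12 | intermediate (not isolated)
16 | (4aR,9aS)-2,3-dihydroxy-3,9-dimethyl-9-(4-methylpent-3-en-1-yl)-1,2,3,4,4a,8,9,9a-octahydro-5H-benzo[7]annulen-5-one | O=C1C=CC[C@](C)(CCC=C(C)C)[C@H]2C[C@@H](O)[C@@](O)(C)C[C@@H]12 | intermediate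
17 | 6-(hydroxymethyl) derivative of 16 | O=C1C(CO)=CC[C@](C)(CCC=C(C)C)[C@H]2C[C@@H](O)[C@@](O)(C)C[C@@H]12 | intermediate
18 | 6-[(tert-butyldimethylsilyloxy)methyl] derivative of 16 | O=C1C(CO[Si](C)(C)C(C)(C)C)=CC[C@](C)(CCC=C(C)C)[C@H]2C[C@@H](O)[C@@](O)(C)C[C@@H]12 | intermediate
19 | (5S,6S,7R)-2-[(tert-butyldimethylsilyloxy)methyl]-5-methyl-5-(4-methylpent-3-en-1-yl)-6-(2-oxoethyl)-7-(2-oxopropyl)cyclohept-2-en-1-one | CC(=O)C[C@H]1C(=O)C(CO[Si](C)(C)C(C)(C)C)=CC[C@](C)(CCC=C(C)C)[C@H]1CC=O | intermediate
20 | (5S,6S,7R)-2-[(tert-butyldimethylsilyloxy)methyl]-5-methyl-5-(4-methylpent-3-en-1-yl)-6-[(E)-2-(3-methylbut-2-enoyloxy)ethenyl]-7-(2-oxopropyl)cyclohept-2-en-1-one | CC(=O)C[C@H]1C(=O)C(CO[Si](C)(C)C(C)(C)C)=CC[C@](C)(CCC=C(C)C)[C@H]1/C=C/OC(=O)C=C(C)C | intermediate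
21 | (5S,6S,7R)-2-(hydroxymethyl)-5-methyl-5-(4-methylpent-3-en-1-yl)-6-[(E)-2-(3-methylbut-2-enoyloxy)ethenyl]-7-(2-oxopropyl)cyclohept-2-en-1-one | CC(=O)C[C@H]1C(=O)C(CO)=CC[C@](C)(CCC=C(C)C)[C@H]1/C=C/OC(=O)C=C(C)C | target

## Step count and least certain steps

Total step count: 16. Longest linear sequence: 15 (steps 1 to 4 and 6 to 16); step 5 is a one-step branch.

Step 6 (key step). Most likely failure: poor enantioface discrimination, because the dienone is a flexible seven-membered ring whose methyl-substituted alkene sits next to the reacting carbon and close to the catalyst aryl group. Vinylogous 1,6-addition of the silyl enol ether, or acid-induced loss of silicon from the diene, could also occur. Fallback (sets out from 5 and 7, returns at 11): the cycloaddition is run without asymmetric induction (Me2AlCl, CH2Cl2, −78 °C), giving 8 together with the enantiomer of 8 F1. The racemate is carried through steps 7 and 8 unchanged; the antipodal series is the enantiomer of silyloxy epoxide 9 F2, the enantiomer of hydroxy ketone 10 F3 and the enantiomer of diol 11 F4. The racemic diol is esterified at the secondary hydroxyl with (S)-2-methoxy-2-phenylacetic acid (DCC, DMAP, CH2Cl2) to give the (S)-O-methylmandelate of 11 F5 and the (S)-O-methylmandelate of the enantiomer of 11 F6. These diastereomers are separated by chromatography, and LiOH in aqueous THF at 0 °C hydrolyses F5 to enantiopure 11.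

Step 9. Most likely failure: radical–polar crossover that ends in aldol closure of the iron enolate onto the C1 ketone instead of protonation. Oligomerisation of the enal acceptor and incomplete facial selectivity at C5 are further risks. Fallback (sets out from 11, returns at 12): methyl acrylate is used as acceptor under the same Fe(acac)3/PhSiH3 conditions, giving the methyl ester F7, in which C5 carries a 2-(methoxycarbonyl)ethyl chain. Saponification (LiOH, THF/H2O) gives the carboxylic acid F8, and EtSH, EDC and DMAP give the S-ethyl thioester F9. Fukuyama reduction (Et3SiH, Pd on carbon, acetone, rt) then delivers aldehyde 12 without touching the C1 ketone.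

Step 15. Most likely failure: formation of the Z enol ester alongside the E isomer under kinetic control. Base-induced aldol closure between the aldehyde arm and the methyl ketone before O-acylation is the second risk. Fallback (sets out from 19, returns at 20): the acylation is driven to completion with excess anhydride without regard to geometry, accepting the (Z)-enol ester F11 beside 20. The mixture is then equilibrated with a catalytic thiyl radical (PhSSPh, light, benzene, rt), whose reversible addition to the enol ester alkene converts F11 into the thermodynamically preferred E isomer 20.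

Step 12. Most likely failure: sluggish conjugate addition of the amine catalyst to a hindered seven-membered enone, so that the reaction stalls. Fallback (sets out from 16, returns at 17): I2 and pyridine in CH2Cl2 give the α-iodo enone F10 by amine addition, iodination and elimination. Stille coupling of F10 with Bu3SnCH2OH (Pd(PPh3)4, CuI, dioxane, 80 °C) installs the hydroxymethyl group and gives 17.

## Further compounds

F1 | step 6 | enantiomer of 8 | O=C1CCC=C(C)[C@@H]2CC(O[Si](C(C)C)(C(C)C)C(C)C)=C(C)C[C@H]12
F2 | step 6 | enantiomer of silyloxy epoxide 9 | O=C1CCC=C(C)[C@@H]2C[C@@]3(O[Si](C(C)C)(C(C)C)C(C)C)O[C@@]3(C)C[C@H]12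
F3 | step 6 | enantiomer of hydroxy ketone 10 | O=C1CCC=C(C)[C@@H]2CC(=O)[C@](O)(C)C[C@H]12
F4 | step 6 | enantiomer of diol 11 | O=C1CCC=C(C)[C@@H]2C[C@H](O)[C@](O)(C)C[C@H]12
F5 | step 6 | (S)-2-methoxy-2-phenylacetate of 11 at the secondary hydroxyl | O=C1CCC=C(C)[C@H]2C[C@@H](OC(=O)[C@@H](OC)c3ccccc3)[C@@](O)(C)C[C@@H]12
F6 | step 6 | (S)-2-methoxy-2-phenylacetate of the enantiomer of 11 | O=C1CCC=C(C)[C@@H]2C[C@H](OC(=O)[C@@H](OC)c3ccccc3)[C@](O)(C)C[C@H]12
F7 | step 9 | methyl 3-[(4aR,9aS)-2,3-dihydroxy-3,9-dimethyl-5-oxodecahydro-1H-benzo[7]annulen-9-yl]propanoate | O=C1CCC[C@](C)(CCC(=O)OC)[C@H]2C[C@@H](O)[C@@](O)(C)C[C@@H]12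
F8 | step 9 | 3-[(4aR,9aS)-2,3-dihydroxy-3,9-dimethyl-5-oxodecahydro-1H-benzo[7]annulen-9-yl]propanoic acid | O=C1CCC[C@](C)(CCC(=O)O)[C@H]2C[C@@H](O)[C@@](O)(C)C[C@@H]12
F9 | step 9 | S-ethyl 3-[(4aR,9aS)-2,3-dihydroxy-3,9-dimethyl-5-oxodecahydro-1H-benzo[7]annulen-9-yl]propanethioate | O=C1CCC[C@](C)(CCC(=O)SCC)[C@H]2C[C@@H](O)[C@@](O)(C)C[C@@H]12
F10 | step 12 | 6-iodo derivative of 16 (α-iodo enone) | O=C1C(I)=CC[C@](C)(CCC=C(C)C)[C@H]2C[C@@H](O)[C@@](O)(C)C[C@@H]12
F11 | step 15 | (Z)-enol ester isomer of 20 | CC(=O)C[C@H]1C(=O)C(CO[Si](C)(C)C(C)(C)C)=CC[C@](C)(CCC=C(C)C)[C@H]1/C=C\OC(=O)C=C(C)C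
A1 | alternative 1 | 1-(8-phenylmenthyloxy)-6-[(tert-butyldimethylsilyloxy)methyl]-5-methyl-5-(4-methylpent-3-enyl)cyclohepta-1,4-diene; hand of the 8-phenylmenthyl group not drawn | C1C(OC2CC(C)CCC2C(C)(C)c2ccccc2)=C[C@H](CO[Si](C)(C)C(C)(C)C)[C@@](C)(CCC=C(C)C)C=C1
A2 | alternative 1 | (Z)-4,8-dimethylnona-1,3,7-triene | C=C/C=C(C)\CCC=C(C)C
A3 | alternative 2 | tetracyclic 8-oxabicyclo[3.2.1]oct-3-en-2-one cycloadduct with acetonide tether ring | [C@]123C(=O)C(CO[Si](C)(C)C(C)(C)C)=C[C@@H](O2)[C@](C)(CCC=C(C)C)[C@H]1C[C@H]4OC(C)(C)O[C@@]4(C)C3
A4 | alternative 3 | cis-2-acetonyl-3-[2-(tert-butyldimethylsilyloxy)ethyl]-4-methylenecycloheptanone | CC(=O)C[C@H]1C(=O)CCCC(=C)[C@H]1CCO[Si](C)(C)C(C)(C)C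
A5 | alternative 3 | (R)-limonene | CC1=CC[C@H](C(C)=C)CC1
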